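**Plan**

- Retrosynthesis: (a) the C-3–CH2 bond joining ring A (the diol ring) to the allylic CH2 is cut by enolate alkylation. (b) In ring B (the bromohydrin ring) the C-4'–C-5' bond, the C-3'–Br bond and the C-4'–O bond are cut together, giving an open chain with a (Z)-vinyl iodide and a primary pinacol boronate. (c) That chain is cut at C-1'–isopropenyl (conjugate addition), at the enoate C=C (cross-metathesis) and at the iodoalkene C=C (Wittig).
- Forward: the chain is built first. Ring B is then closed by bromine-induced contraction of a seven-membered alkenyl boronate complex, whose B–C bonds are temporary and are later exchanged for OH. The isopropenyl methyl is converted to an allylic iodide, which alkylates a ring-A ketone made from (S)-carvone; reduction and desilylation finish the route.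
- Enabling feature: in ring B the tertiary C-4' hydroxyl and the C-3' bromine are cis, and C-4' is bonded to the ring CH2 C-5'. This is the pattern left by anti addition of C-5' and Br across a C-3'=C-4' alkenyl–boron unit followed by stereoretentive exchange of boron for OH.
- Stereochemistry: C-1' comes from the rhodium/BINAP conjugate addition. C-3' and C-4' come from the anti carbobromination of the (Z)-alkene, relayed from C-1' through a chair-like transition state. In ring A, C-4 comes from (S)-carvone, C-1 from epoxidation anti to the isopropenyl group, C-3 from alkylation anti to it, and C-2 from axial hydride delivery.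

Key step: step 5

Assumption: (S)-BINAP is taken, by analogy with the usual sense of induction for (E)-β-alkyl enoates, to give (3R)-5; its antipode is used if the sense proves opposite. Ring A is numbered C-1 = C(OH)CH3, C-2 = CHOH, C-3 = side-chain carbon, C-4 = isopropenyl carbon; ring B is numbered C-1' = attachment carbon, C-3' = CHBr, C-4' = C(OH)CH3.

**Route**

Step 1
Reactants: 1 but-3-enylboronic acid pinacol ester; 2 methyl acrylate
Product: 3 methyl (2E)-5-(4,4,5,5-tetramethyl-1,3,2-dioxaborolan-2-yl)pent-2-enoate
Conditions: 2 (3 equiv), second-generation Grubbs catalyst RuCl2(=CHPh)(PCy3)(H2IMes) (3 mol%), CH2Cl2, 40 °C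
Reagents that add atoms: none
Why: Olefin cross-metathesis of a terminal alkene with an acrylate is selective for the cross product and should give the (E)-enoate under thermodynamic control; no stereocenter is formed.

Step 2
Reactants: 3 the (E)-enoate; 4 potassium trifluoro(prop-1-en-2-yl)borate
Product: 5 methyl (3R)-4-methyl-3-[2-(4,4,5,5-tetramethyl-1,3,2-dioxaborolan-2-yl)ethyl]pent-4-enoate
Conditions: [Rh(cod)2]BF4 (3 mol%), (S)-BINAP, toluene/H2O 10:1, 100 °C
Reagents that add atoms: none
Why: Rhodium-catalysed asymmetric conjugate addition (Hayashi–Miyaura reaction) of an alkenyl trifluoroborate to an (E)-enoate, in which the alkyl pinacol boronate does not transmetalate, should set C-3 (the later C-1') through face selection by the BINAP ligand in the carbometalation.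

Step 3
Reactants: 5 the ester
Product: 6 (3R)-4-methyl-3-[2-(4,4,5,5-tetramethyl-1,3,2-dioxaborolan-2-yl)ethyl]pent-4-enal
Conditions: i-Bu2AlH (1.1 equiv), CH2Cl2, −78 °C; MeOH, aqueous Rochelle salt
Reagents that add atoms: none
Why: Partial ester reduction stops at the aldehyde because the aluminium hemiacetal is stable at −78 °C, and the boronate, the alkene and the stereocenter are untouched.

Step 4
Reactants: 6 the aldehyde
Product: 7 2-[(3R,5Z)-6-iodo-3-(prop-1-en-2-yl)hept-5-en-1-yl]-4,4,5,5-tetramethyl-1,3,2-dioxaborolane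
Conditions: Ph3PEtI, n-BuLi, THF, 0 °C; I2, −78 °C; NaN(SiMe3)2, −20 °C; then 6, −78 °C to rt
Reagents that add atoms: ethyltriphenylphosphonium iodide CC[P+](c1ccccc1)(c1ccccc1)c1ccccc1.[I-]; iodine II
Why: Stork–Zhao-type Wittig olefination with the non-stabilised α-iodoethylidene ylide should give the (Z)-2-iodoalkene (iodine cis to the chain) through the kinetically favoured cis-oxaphosphetane.

Step 5
Reactants: 7 the (Z)-vinyl iodide boronate
Product: 10 2-[(1R,2R,4R)-2-bromo-1-methyl-4-(prop-1-en-2-yl)cyclohexyl]-4,4,5,5-tetramethyl-1,3,2-dioxaborolane, via alkenyllithium 8 (not isolated), via cyclic boronate complex 9 (not isolated)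
Conditions: t-BuLi (2.05 equiv), Et2O/THF, 0.01 M, −78 °C; then NBS (1.05 equiv), THF, −78 to 0 °C
Reagents that add atoms: N-bromosuccinimide O=C1CCC(=O)N1Br
Why: Proposed new method: iodine–lithium exchange at the vinyl iodide should outpace addition of t-BuLi to the pinacol boronate, and the (Z)-alkenyllithium 8 adds to the tethered boron to close the seven-membered spiro boronate complex 9, a ring that is not in the target; NBS then brominates the electron-rich alkenyl–boron π bond at the CH carbon while the ring CH2 on boron shifts antiperiplanar to the incoming bromine onto the methyl-bearing carbon, so that the boracycle contracts to the cyclohexane and the C-1–C-6 bond of 10 is formed (a 6-exo-tet opening of the bromonium ion by the migrating B–C bond). The closest known reaction types are the Zweifel olefination (halogen-induced 1,2-metallate shift of alkenyl boronate complexes) and the selenium- or radical-induced 1,2-metallate rearrangements of alkenyl boronate complexes, including ring-contracting versions on smaller cyclic alkenyl boronates; new here are the seven-to-six contraction and the survival of the β-bromo boronic ester. C-1 and C-2 are set by the anti addition of carbon and bromine across the (Z)-alkene, which places bromine equatorial (anti to the new ring bond) and boron axial and cis to it; C-2 relative to C-4 is set by a chair-like transition state with the isopropenyl group equatorial, which should give the 2,4-cis isomer. The step needs bromination of the boronate alkene in preference to the isopropenyl group, secured by the much higher nucleophilicity of the ate complex at −78 °C, and it needs the bromo boronate to persist: boron and bromine are cis on the new ring and cannot become antiperiplanar, so the boron–halide elimination that ends a Zweifel olefination has no low-energy path. High dilution favours ring closure at boron over oligomeric ate complexes.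

Step 6
Reactants: 10 the bromo boronic ester
Product: 11 (1S,2R,4R)-2-bromo-1-methyl-4-(prop-1-en-2-yl)cyclohexan-1-ol
Conditions: NaBO3·4H2O, THF/H2O 1:1, rt
Reagents that add atoms: sodium perborate [Na+].[Na+].O[B-]1(O)OO[B-](O)(O)OO1
Why: Oxidation of the tertiary boronic ester proceeds by 1,2-shift of carbon from boron to oxygen with retention, so the hydroxyl takes the place of boron, cis to bromine; this cis-bromohydrin cannot close to an epoxide under the mildly basic conditions.

Step 7
Reactants: 11 the bromohydrin
Product: 12 (1S,2R,4R)-2-bromo-4-(3-chloroprop-1-en-2-yl)-1-methylcyclohexan-1-ol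
Conditions: Ca(OCl)2, solid CO2, CH2Cl2/H2O, 0 °C
Reagents that add atoms: calcium hypochlorite [Ca+2].[O-]Cl.[O-]Cl
Why: Ene-type allylic chlorination of an isopropenyl group by hypochlorous acid (chloronium formation, then loss of a methyl proton) should give the 2-(chloromethyl)vinyl group at the only alkene in the molecule, with no change at any stereocenter.

Step 8
Reactants: 12 the allylic chloride
Product: 13 {[(1S,2R,4R)-2-bromo-4-(3-chloroprop-1-en-2-yl)-1-methylcyclohexyl]oxy}(trimethyl)silane
Conditions: TMSOTf, 2,6-lutidine, CH2Cl2, −78 °C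
Reagents that add atoms: trimethylsilyl trifluoromethanesulfonate C[Si](C)(C)OS(=O)(=O)C(F)(F)F
Why: Silylation of the hindered tertiary alcohol with a silyl triflate masks the proton that would otherwise quench the enolate in step 14.

Step 9
Reactants: 13 the silyl ether chloride
Product: 14 {[(1S,2R,4R)-2-bromo-4-(3-iodoprop-1-en-2-yl)-1-methylcyclohexyl]oxy}(trimethyl)silane
Conditions: NaI, acetone, rt, dark
Reagents that add atoms: sodium iodide [Na+].[I-]
Why: Finkelstein exchange occurs at the allylic chloride only, because the secondary bromide sits next to a quaternary carbon and is inert to SN2 displacement.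

Step 10
Reactants: 15 (S)-(+)-carvone
Product: 16 (1S,4S,6S)-1-methyl-4-(prop-1-en-2-yl)-7-oxabicyclo[4.1.0]heptan-2-one
Conditions: 30% H2O2, NaOH (cat.), MeOH, 0 °C
Reagents that add atoms: hydrogen peroxide OO
Why: Weitz–Scheffer nucleophilic epoxidation attacks only the enone, and conjugate addition of hydroperoxide anti to the isopropenyl group sets both epoxide carbons (oxygen trans to isopropenyl).

Step 11
Reactants: 16 the epoxy ketone
Product: 17 (1S,2R,4S)-1-methyl-4-(prop-1-en-2-yl)cyclohexane-1,2-diol (with its C-2 epimer)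
Conditions: LiAlH4, THF, 0 °C to reflux
Reagents that add atoms: none
Why: Hydride reduces the ketone and then opens the epoxide by SN2 attack at the less substituted CH carbon, so the tertiary C–O bond and its configuration are kept; the C-2 carbinol (expected mainly from attack anti to the epoxide oxygen) is removed in step 12.

Step 12
Reactants: 17 the diol
Product: 18 (2S,5S)-2-hydroxy-2-methyl-5-(prop-1-en-2-yl)cyclohexan-1-one
Conditions: IBX, DMSO, rt
Reagents that add atoms: none
Why: IBX oxidation converts the secondary alcohol of a 1,2-diol to the α-hydroxy ketone without glycol cleavage and leaves the tertiary alcohol and the alkene alone.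

Step 13
Reactants: 18 the hydroxy ketone
Product: 19 (2S,5S)-2-methyl-5-(prop-1-en-2-yl)-2-[(trimethylsilyl)oxy]cyclohexan-1-one
Conditions: TMSCl, imidazole, DMF, rt
Reagents that add atoms: chlorotrimethylsilane C[Si](C)(C)Cl
Why: Silylation of the tertiary α-hydroxyl gives an α-silyloxy ketone, a class whose lithium enolates are stable and react cleanly at carbon.

Step 14
Reactants: 19 the silyloxy ketone; 14 the allylic iodide
Product: 21 (2S,5S,6R)-6-{2-[(1R,3R,4S)-3-bromo-4-methyl-4-[(trimethylsilyl)oxy]cyclohexyl]prop-2-en-1-yl}-2-methyl-5-(prop-1-en-2-yl)-2-[(trimethylsilyl)oxy]cyclohexan-1-one, via lithium enolate 20 (not isolated)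
Conditions: LiN(i-Pr)2, THF, −78 °C; then 14, DMPU, −78 to −20 °C
Reagents that add atoms: none
Why: Enolate alkylation can occur only at C-6 (C-2 is quaternary), and the allylic iodide should approach anti to the adjacent isopropenyl group, setting C-6 trans to it, which is also the more stable equatorial arrangement.

Step 15
Reactants: 21 the coupled ketone
Product: 23 (1S,2S,3R,4S)-3-{2-[(1R,3R,4S)-3-bromo-4-hydroxy-4-methylcyclohexyl]prop-2-en-1-yl}-1-methyl-4-(prop-1-en-2-yl)cyclohexane-1,2-diol, via bis-silyl ether alcohol 22 (not isolated)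
Conditions: NaBH4, MeOH, 0 °C; then 1 M HCl, rt
Reagents that add atoms: none
Why: Borohydride reduction by axial hydride delivery (the equatorial face is shielded by the axial C-2 methyl) should give the equatorial alcohol, trans to the neighbouring oxygen and to the side chain, and the acidic work-up hydrolyses both trimethylsilyl ethers.

**Compound list**

1 | but-3-enylboronic acid pinacol ester | C=CCCB1OC(C)(C)C(C)(C)O1 | starting material
2 | methyl acrylate | C=CC(=O)OC | starting material
3 | methyl (2E)-5-(4,4,5,5-tetramethyl-1,3,2-dioxaborolan-2-yl)pent-2-enoate | COC(=O)/C=C/CCB1OC(C)(C)C(C)(C)O1 | intermediate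
4 | potassium trifluoro(prop-1-en-2-yl)borate | [K+].C=C(C)[B-](F)(F)F | starting material
5 | methyl (3R)-4-methyl-3-[2-(4,4,5,5-tetramethyl-1,3,2-dioxaborolan-2-yl)ethyl]pent-4-enoate | C=C(C)[C@@H](CC(=O)OC)CCB1OC(C)(C)C(C)(C)O1 | intermediate
6 | (3R)-4-methyl-3-[2-(4,4,5,5-tetramethyl-1,3,2-dioxaborolan-2-yl)ethyl]pent-4-enal | C=C(C)[C@@H](CC=O)CCB1OC(C)(C)C(C)(C)O1 | intermediate
7 | 2-[(3R,5Z)-6-iodo-3-(prop-1-en-2-yl)hept-5-en-1-yl]-4,4,5,5-tetramethyl-1,3,2-dioxaborolane | C=C(C)[C@@H](C/C=C(/C)I)CCB1OC(C)(C)C(C)(C)O1 | intermediate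
8 | (Z)-alkenyllithium from 7 (lithium in place of iodine) | C=C(C)[C@@H](C/C=C(/C)[Li])CCB1OC(C)(C)C(C)(C)O1 | intermediate (not isolated)
9 | lithium pinacolato spiro boronate of (5R)-2-methyl-5-(prop-1-en-2-yl)-1-boracyclohept-2-ene | [Li+].CC1=CC[C@H](C(C)=C)CC[B-]12OC(C)(C)C(C)(C)O2 | intermediate (not isolated)
10 | 2-[(1R,2R,4R)-2-bromo-1-methyl-4-(prop-1-en-2-yl)cyclohexyl]-4,4,5,5-tetramethyl-1,3,2-dioxaborolane | C=C(C)[C@@H]1CC[C@](C)(B2OC(C)(C)C(C)(C)O2)[C@H](Br)C1 | intermediate
11 | (1S,2R,4R)-2-bromo-1-methyl-4-(prop-1-en-2-yl)cyclohexan-1-ol | C=C(C)[C@@H]1CC[C@](C)(O)[C@H](Br)C1 | intermediate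
12 | (1S,2R,4R)-2-bromo-4-(3-chloroprop-1-en-2-yl)-1-methylcyclohexan-1-ol | ClCC(=C)[C@@H]1CC[C@](C)(O)[C@H](Br)C1 | intermediate
13 | {[(1S,2R,4R)-2-bromo-4-(3-chloroprop-1-en-2-yl)-1-methylcyclohexyl]oxy}(trimethyl)silane | ClCC(=C)[C@@H]1CC[C@](C)(O[Si](C)(C)C)[C@H](Br)C1 | intermediate
14 | {[(1S,2R,4R)-2-bromo-4-(3-iodoprop-1-en-2-yl)-1-methylcyclohexyl]oxy}(trimethyl)silane | ICC(=C)[C@@H]1CC[C@](C)(O[Si](C)(C)C)[C@H](Br)C1 | intermediate
15 | (S)-(+)-carvone | CC1=CC[C@@H](CC1=O)C(C)=C | starting material
16 | (1S,4S,6S)-1-methyl-4-(prop-1-en-2-yl)-7-oxabicyclo[4.1.0]heptan-2-one (epoxide oxygen trans to isopropenyl) | C1[C@@H](C(C)=C)C[C@@H]2O[C@]2(C)C1=O | intermediate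
17 | (1S,2R,4S)-1-methyl-4-(prop-1-en-2-yl)cyclohexane-1,2-diol (major C-2 epimer drawn) | C1[C@@H](C(=C)C)CC[C@](C)(O)[C@@H]1O | intermediate
18 | (2S,5S)-2-hydroxy-2-methyl-5-(prop-1-en-2-yl)cyclohexan-1-one | O=C1C[C@@H](C(C)=C)CC[C@]1(C)O | intermediate
19 | (2S,5S)-2-methyl-5-(prop-1-en-2-yl)-2-[(trimethylsilyl)oxy]cyclohexan-1-one | O=C1C[C@@H](C(C)=C)CC[C@]1(C)O[Si](C)(C)C | intermediate
20 | lithium enolate of 19 (C-1=C-6) | [Li+].[O-]C1=C[C@@H](C(C)=C)CC[C@]1(C)O[Si](C)(C)C | intermediate (not isolated)
21 | (2S,5S,6R)-6-{2-[(1R,3R,4S)-3-bromo-4-methyl-4-[(trimethylsilyl)oxy]cyclohexyl]prop-2-en-1-yl}-2-methyl-5-(prop-1-en-2-yl)-2-[(trimethylsilyl)oxy]cyclohexan-1-one | C=C(C[C@@H]1[C@@H](C(=C)C)CC[C@](C)(O[Si](C)(C)C)C1=O)[C@@H]1CC[C@](C)(O[Si](C)(C)C)[C@H](Br)C1 | intermediate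
22 | (1S,2S,5S,6R)-cyclohexan-1-ol corresponding to 21 (both trimethylsilyl ethers intact) | C=C(C[C@@H]1[C@@H](C(=C)C)CC[C@](C)(O[Si](C)(C)C)[C@H]1O)[C@@H]1CC[C@](C)(O[Si](C)(C)C)[C@H](Br)C1 | intermediate (not isolated)
23 | (1S,2S,3R,4S)-3-{2-[(1R,3R,4S)-3-bromo-4-hydroxy-4-methylcyclohexyl]prop-2-en-1-yl}-1-methyl-4-(prop-1-en-2-yl)cyclohexane-1,2-diol | C=C(C[C@@H]1[C@@H](C(=C)C)CC[C@](C)(O)[C@H]1O)[C@@H]1CC[C@](C)(O)[C@H](Br)C1 | target

**Step count**

Total step count: 15. Longest linear sequence: 11 steps (steps 1 to 9, then 14 and 15).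

**Steps most likely to fail**

1. Step 5. The bromo boronate may be lost by boron–bromide elimination to the cyclohexene, t-BuLi may add to boron before the exchange, ate complexes may form between molecules, or the bromination may show poor facial selectivity with respect to C-4.

2. Step 2. Enantiofacial discrimination may be insufficient for an alkenyl group adding to an open-chain enoate, and the trifluoroborate may be lost by protodeboronation. The fallback sets out from trifluoroborate 4 and comes back at aldehyde 6; it sets the stereocenter on a cyclic acceptor before the boron arm exists. Rhodium/(R)-BINAP addition of 4 to 5,6-dihydro-2H-pyran-2-one gives (4R)-4-(prop-1-en-2-yl)oxan-2-one F1. Opening with Me(MeO)NH·HCl and Me3Al gives (3R)-3-(2-hydroxyethyl)-N-methoxy-N,4-dimethylpent-4-enamide F2. I2, PPh3 and imidazole give (3S)-3-(2-iodoethyl)-N-methoxy-N,4-dimethylpent-4-enamide F3. CuI-catalysed borylation with B2pin2 and LiOMe gives (3R)-N-methoxy-N,4-dimethyl-3-[2-(4,4,5,5-tetramethyl-1,3,2-dioxaborolan-2-yl)ethyl]pent-4-enamide F4, and i-Bu2AlH at −78 °C reduces F4 to 6.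

3. Step 4. The Z-selectivity of the iodo-ylide olefination may erode, the ylide may add to the boronate, and the iodophosphonium salt may decompose. The fallback sets out from aldehyde 6 and comes back at boronic ester 10 through the same alkenyllithium 8. Dibromo-olefination of 6 (CBr4, PPh3) gives 2-[(3R)-6,6-dibromo-3-(prop-1-en-2-yl)hex-5-en-1-yl]-4,4,5,5-tetramethyl-1,3,2-dioxaborolane F5. Negishi coupling with MeZnCl and Pd(PPh3)4 replaces only the bromine trans to the chain and gives 2-[(3R,5Z)-6-bromo-3-(prop-1-en-2-yl)hept-5-en-1-yl]-4,4,5,5-tetramethyl-1,3,2-dioxaborolane F6. Bromine–lithium exchange of F6 with t-BuLi gives 8, which continues as in step 5 to 10.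

**Further compounds**

F1 | step 2 | (4R)-4-(prop-1-en-2-yl)oxan-2-one | C=C(C)[C@H]1CC(=O)OCC1
F2 | step 2 | (3R)-3-(2-hydroxyethyl)-N-methoxy-N,4-dimethylpent-4-enamide | C=C(C)[C@@H](CC(=O)N(C)OC)CCO
F3 | step 2 | (3S)-3-(2-iodoethyl)-N-methoxy-N,4-dimethylpent-4-enamide | C=C(C)[C@@H](CC(=O)N(C)OC)CCI
F4 | step 2 | (3R)-N-methoxy-N,4-dimethyl-3-[2-(4,4,5,5-tetramethyl-1,3,2-dioxaborolan-2-yl)ethyl]pent-4-enamide | C=C(C)[C@@H](CC(=O)N(C)OC)CCB1OC(C)(C)C(C)(C)O1
F5 | step 4 | 2-[(3R)-6,6-dibromo-3-(prop-1-en-2-yl)hex-5-en-1-yl]-4,4,5,5-tetramethyl-1,3,2-dioxaborolane | C=C(C)[C@@H](CC=C(Br)Br)CCB1OC(C)(C)C(C)(C)O1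
F6 | step 4 | 2-[(3R,5Z)-6-bromo-3-(prop-1-en-2-yl)hept-5-en-1-yl]-4,4,5,5-tetramethyl-1,3,2-dioxaborolane | C=C(C)[C@@H](C/C=C(/C)Br)CCB1OC(C)(C)C(C)(C)O1
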